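## Retrosynthetic overview

1. Feature: in each half, ring C (O1–C2–C3–C4–C4a–C8a) contains the ortho-quinone methide heterodiene O1=C8a–C4a=C4 built on ring A. C2=C3 with ring B is a 4-oxygenated styrene. Cutting O1–C2 and C3–C4 in both halves gives one 6,6''-linked bis(salicylaldehyde) and two styrenes.
2. C4=O travels through the cycloaddition as C4–OMe, which comes from the orthoformate-derived cation. It is regained by solvolysis and oxidation, and the six benzyl ethers are removed last.
3. C6–C6'' is cut to an aryl iodide (Ullmann). Iodine is placed between O5 and O7 by iodination ortho to a free 5-OH while O1 is masked as a MOM ether. This detour is needed because halogenation of O-protected 3,5-dialkoxyphenols tends to hit the carbon that would become C8.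
4. Ring order: rings A (purchased), then the biaryl, then both rings C in one operation. Rings B arrive with the styrene.

Key step: step 8

Assumption: the target string defines no configuration for the C6–C6'' axis, which is flanked by four oxygen substituents. All biaryls are therefore drawn without an axial descriptor, atropisomers of 6–17 are carried together, and only C2 and C2'' are controlled.

## Route

Step 1
Reactants: 1 2,4,6-trihydroxybenzaldehyde
Product: 2 4-(benzyloxy)-2,6-dihydroxybenzaldehyde
Conditions: BnBr (1.0 equiv), K2CO3 (1.0 equiv), DMF, 0 °C to rt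
Reagents that add atoms: benzyl bromide, BrCc1ccccc1
Why: Williamson etherification; the 4-OH, para to the formyl group, is the most acidic and least hindered hydroxyl and is not engaged with the carbonyl oxygen, so one equivalent of base and halide should alkylate it first.

Step 2
Reactants: 2 4-(benzyloxy)-2,6-dihydroxybenzaldehyde
Product: 3 4-(benzyloxy)-2-hydroxy-6-(methoxymethoxy)benzaldehyde
Conditions: MOMCl (1.1 equiv), iPr2NEt, CH2Cl2, 0 °C
Reagents that add atoms: chloromethyl methyl ether, COCCl
Why: MOM protection (O-alkylation); the two hydroxyls are equivalent, and once one has reacted the other is locked in a strong chelate with the aldehyde, which should stop the reaction at the mono-ether that masks the future O1.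

Step 3
Reactants: 3 4-(benzyloxy)-2-hydroxy-6-(methoxymethoxy)benzaldehyde
Product: 4 4-(benzyloxy)-2-hydroxy-3-iodo-6-(methoxymethoxy)benzaldehyde
Conditions: NIS (1.0 equiv), CH2Cl2, 0 °C, dark
Reagents that add atoms: N-iodosuccinimide, O=C1CCC(=O)N1I
Why: Electrophilic aromatic iodination; C3 is ortho to the free chelated phenol, para to the MOM ether and less crowded than C5 between two ethers, the pattern established for 2-hydroxy-4,6-dialkoxyaryl carbonyl compounds, so iodine should enter between the oxygens that become O5 and O7.

Step 4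
Reactants: 4 4-(benzyloxy)-2-hydroxy-3-iodo-6-(methoxymethoxy)benzaldehyde
Product: 5 2,4-bis(benzyloxy)-3-iodo-6-(methoxymethoxy)benzaldehyde
Conditions: BnBr (1.3 equiv), K2CO3, DMF, 60 °C
Reagents that add atoms: benzyl bromide, BrCc1ccccc1
Why: Williamson etherification; warming in DMF breaks the chelate of the only remaining phenol, while the MOM ether, aryl iodide and non-enolisable aldehyde are inert to carbonate.

Step 5
Reactants: 5 2,4-bis(benzyloxy)-3-iodo-6-(methoxymethoxy)benzaldehyde (two molecules)
Product: 6 2,2',6,6'-tetrakis(benzyloxy)-4,4'-bis(methoxymethoxy)biphenyl-3,3'-dicarbaldehyde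
Conditions: activated Cu powder (5 equiv), DMF, 150 °C, Ar
Reagents that add atoms: none
Why: Ullmann reductive homocoupling; insertion of zerovalent copper into the C–I bond and coupling of the arylcopper with a second iodide is the established way to hexaoxygenated biphenyls with two ortho alkoxy groups per ring, tolerates a carbonyl group, and forms C6–C6''.

Step 6
Reactants: 6 2,2',6,6'-tetrakis(benzyloxy)-4,4'-bis(methoxymethoxy)biphenyl-3,3'-dicarbaldehyde
Product: 7 2,2',6,6'-tetrakis(benzyloxy)-4,4'-dihydroxybiphenyl-3,3'-dicarbaldehyde (the 6,6''-linked bis(salicylaldehyde))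
Conditions: 3 M aq HCl, THF, 50 °C
Reagents that add atoms: none
Why: Acid hydrolysis of the MOM acetals; formaldehyde acetals ortho to a formyl group cleave under mild aqueous acid that leaves benzyl ethers and aldehydes untouched, freeing both O1–H groups.

Step 7
Reactants: 8 4-(benzyloxy)benzaldehyde
Product: 9 4-(benzyloxy)styrene
Conditions: Ph3PCH3Br, KOtBu, THF, 0 °C to rt
Reagents that add atoms: methyltriphenylphosphonium bromide, C[P+](c1ccccc1)(c1ccccc1)c1ccccc1.[Br-]
Why: Wittig methylenation of a non-enolisable aromatic aldehyde with the unstabilised ylide is reliable and leaves the benzyl ether intact.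

Step 8
Reactants: 7 bis(salicylaldehyde); 9 4-(benzyloxy)styrene; 10 trimethyl orthoformate
Product: 14 hexa-O-benzyl (2S,4S,2''S,4''S)-4,4''-dimethoxy-6,6''-biflavan (2,4-cis in both halves), via bis(dimethyl acetal) 11 (not isolated), via methoxy ortho-quinone methide cation 12 (not isolated), via mono-cycloadduct acetal 13 (not isolated)
Conditions: first 10 (2.2 equiv), imidodiphosphorimidate acid HN[P(=NSO2CF3)(O,O'-3,3'-Ar2-1,1'-binaphthalene-2,2'-diyl)]2 with Ar = 3,5-(CF3)2C6H3 (10 mol %), 5 Å MS, CHCl3/toluene, rt; then 9 (5 equiv, slow addition), −40 to −20 °C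
Reagents that add atoms: trimethyl orthoformate (10), COC(OC)OC
Why: Proposed new method: the acid and the orthoformate convert each formyl group into its dimethyl acetal (11), loss of methanol gives the O-protonated 4-methoxy ortho-quinone methide 12 (O1=C8a–C4a=C4) as a contact ion pair with the confined chiral anion, and the CH2 terminus of 9 attacks C4 while the charge building at the 4-benzyloxybenzylic carbon is quenched by O1, an asynchronous inverse-demand hetero-Diels–Alder reaction that rearomatises ring A and then repeats on the second half of 13. The closest known reaction types are the achiral acid-promoted three-component chroman synthesis from salicylaldehydes, trimethyl orthoformate and styrenes, and chiral phosphoric or imidodiphosphoric acid catalysed cycloadditions of ortho-quinone methides, whereas an intermolecular, enantioselective and twofold version with a styrene has not been shown. Each ring C closes in an untethered intermolecular [4+2] mode, with C3–C4 leading and O1–C2 completing the six-membered pyran. C2 and C2'' are controlled by the chiral anion, which is hydrogen-bonded to the phenolic O1–H of the cation, sits at the site of O1–C2 bond formation and decides which styrene face is presented (both antipodes of the acid are accessible, so the one leading to 2S is used), while C4 and C4'' follow from the endo-type approach that places aryl and methoxy cis and are erased in step 10, so any 2,4-trans material with 2S converges. The step needs regioselectivity (aryl next to oxygen), secured by the para-benzyloxy group that polarises the styrene and stabilises charge at C2, chemoselectivity for the styrene over ring A carbons, secured by the blocked C6, the excess of styrene and complete acetal formation before the styrene is added so that no dialkoxycarbenium ion consumes it, and catalyst control that overrides the biaryl axis and the first-formed ring. Because two independent additions are made, the minor sense of attack should end mainly in the separable 2S,2''R diastereomer, which raises the enantiopurity of the 2S,2''S product.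

Step 9
Reactants: 14 hexa-O-benzyl (2S,4S,2''S,4''S)-4,4''-dimethoxy-6,6''-biflavan
Product: 15 hexa-O-benzyl (2S,2''S)-6,6''-biflavan-4,4''-diol (mixture of C4 and C4'' epimers)
Conditions: TsOH·H2O (10 mol %), THF/H2O 4:1, high dilution (about 5 mM), rt
Reagents that add atoms: water, O
Why: Acid-catalysed SN1 solvolysis; the C4–OMe bond ionises readily because three oxygen donors of ring A stabilise the cation, a large excess of water at high dilution should trap it faster than C8 of another molecule can, and the C2–O1 bond is not touched, so 2S and 2''S are retained.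

Step 10
Reactants: 15 hexa-O-benzyl (2S,2''S)-6,6''-biflavan-4,4''-diol
Product: 16 hexa-O-benzyl-(2S,2''S)-succedaneaflavanone
Conditions: Dess–Martin periodinane (3 equiv), NaHCO3, CH2Cl2, 0 °C to rt
Reagents that add atoms: none
Why: Dess–Martin oxidation under buffered, non-basic conditions converts all C4 epimers into the same diketone, removes the C4 stereocentres and avoids the base-induced retro-oxa-Michael opening that would racemise C2.

Step 11
Reactants: 16 hexa-O-benzyl-(2S,2''S)-succedaneaflavanone
Product: 17 succedaneaflavanone, (2S,2''S)-6,6''-binaringenin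
Conditions: H2 (1 atm), Pd/C (10 wt % Pd), THF/MeOH, rt, stopped at full debenzylation
Reagents that add atoms: none
Why: Catalytic hydrogenolysis cleaves the six O-benzyl bonds under neutral conditions, in which the strongly conjugated C4 ketone and the cyclic C2–O1 bond react much more slowly and C2 does not epimerise.

## Compound list

1 | 2,4,6-trihydroxybenzaldehyde | O=Cc1c(O)cc(O)cc1O | starting material
2 | 4-(benzyloxy)-2,6-dihydroxybenzaldehyde | O=Cc1c(O)cc(OCc2ccccc2)cc1O | intermediate
3 | 4-(benzyloxy)-2-hydroxy-6-(methoxymethoxy)benzaldehyde | O=Cc1c(O)cc(OCc2ccccc2)cc1OCOC | intermediate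
4 | 4-(benzyloxy)-2-hydroxy-3-iodo-6-(methoxymethoxy)benzaldehyde | O=Cc1c(O)c(I)c(OCc2ccccc2)cc1OCOC | intermediate
5 | 2,4-bis(benzyloxy)-3-iodo-6-(methoxymethoxy)benzaldehyde | O=Cc1c(OCc2ccccc2)c(I)c(OCc2ccccc2)cc1OCOC | intermediate
6 | 2,2',6,6'-tetrakis(benzyloxy)-4,4'-bis(methoxymethoxy)biphenyl-3,3'-dicarbaldehyde | O=Cc1c(OCOC)cc(OCc2ccccc2)c(-c2c(OCc3ccccc3)cc(OCOC)c(C=O)c2OCc2ccccc2)c1OCc1ccccc1 | intermediate
7 | 2,2',6,6'-tetrakis(benzyloxy)-4,4'-dihydroxybiphenyl-3,3'-dicarbaldehyde (key-step precursor) | O=Cc1c(O)cc(OCc2ccccc2)c(-c2c(OCc3ccccc3)cc(O)c(C=O)c2OCc2ccccc2)c1OCc1ccccc1 | intermediate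
8 | 4-(benzyloxy)benzaldehyde | O=Cc1ccc(OCc2ccccc2)cc1 | starting material
9 | 4-(benzyloxy)styrene | C=Cc1ccc(OCc2ccccc2)cc1 | intermediate
10 | trimethyl orthoformate | COC(OC)OC | starting material
11 | bis(dimethyl acetal) of 7 | COC(OC)c1c(O)cc(OCc2ccccc2)c(-c2c(OCc3ccccc3)cc(O)c(C(OC)OC)c2OCc2ccccc2)c1OCc1ccccc1 | intermediate
12 | O-protonated 4-methoxy ortho-quinone methide cation, drawn as the oxocarbenium form, ion pair with the catalyst anion, second half still acetal | C[O+]=Cc1c(O)cc(OCc2ccccc2)c(-c2c(OCc3ccccc3)cc(O)c(C(OC)OC)c2OCc2ccccc2)c1OCc1ccccc1 | intermediate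
13 | (2S,4S)-mono-cycloadduct carrying the second ring A as hydroxy acetal | CO[C@H]1C[C@@H](c2ccc(OCc3ccccc3)cc2)Oc2cc(OCc3ccccc3)c(-c3c(OCc4ccccc4)cc(O)c(C(OC)OC)c3OCc3ccccc3)c(OCc3ccccc3)c21 | intermediate
14 | hexa-O-benzyl (2S,4S,2''S,4''S)-4,4''-dimethoxy-6,6''-biflavan (key-step product) | CO[C@H]1C[C@@H](c2ccc(OCc3ccccc3)cc2)Oc2cc(OCc3ccccc3)c(-c3c(OCc4ccccc4)cc4c(c3OCc3ccccc3)[C@@H](OC)C[C@@H](c3ccc(OCc5ccccc5)cc3)O4)c(OCc3ccccc3)c21 | intermediate
15 | hexa-O-benzyl (2S,2''S)-6,6''-biflavan-4,4''-diol, C4 and C4'' epimers | OC1C[C@@H](c2ccc(OCc3ccccc3)cc2)Oc2cc(OCc3ccccc3)c(-c3c(OCc4ccccc4)cc4c(c3OCc3ccccc3)C(O)C[C@@H](c3ccc(OCc5ccccc5)cc3)O4)c(OCc3ccccc3)c21 | intermediate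
16 | hexa-O-benzyl-(2S,2''S)-succedaneaflavanone | O=C1C[C@@H](c2ccc(OCc3ccccc3)cc2)Oc2cc(OCc3ccccc3)c(-c3c(OCc4ccccc4)cc4c(c3OCc3ccccc3)C(=O)C[C@@H](c3ccc(OCc5ccccc5)cc3)O4)c(OCc3ccccc3)c21 | intermediate
17 | succedaneaflavanone, (2S,2''S) | O=C1C[C@@H](c2ccc(O)cc2)Oc2cc(O)c(-c3c(O)cc4c(c3O)C(=O)C[C@@H](c3ccc(O)cc3)O4)c(O)c21 | target

## Step count and risks

Total step count: 11. Longest linear sequence: 10 steps (steps 1–6 and 8–11). Step 7 is a one-step side branch.

**Step 8**
- What may go wrong:
  - insufficient facial selectivity in one or both additions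
  - acid-induced oligomerisation of the styrene
  - Friedel–Crafts attack of the cation on C8 of another ring A
  - renewed ionisation at C4 of the adduct, followed by elimination or a further styrene addition
- Fallback by known chemistry, from 6 back to 16:
  - Addition of MeMgBr (THF, 0 °C) to both formyl groups of 6 gives the bis(1-hydroxyethyl)biaryl F1.
  - Dess–Martin oxidation gives the bis(acetophenone) F2.
  - Heating with N,N-dimethylformamide dimethyl acetal gives the bis(enaminone) F3.
  - Aqueous HCl removes the MOM groups and closes both pyranone rings to the tetra-O-benzyl 6,6''-bichromone F4.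
  - Rhodium-catalysed asymmetric 1,4-addition of 4-(benzyloxy)phenylboronic acid to both chromone C2=C3 bonds then gives 16. The catalyst is [Rh(OH)(cod)]2 with the electron-poor axially chiral bisphosphine MeO-F12-BIPHEP (the antipode that gives 2S), in toluene/H2O at rt.
  - Steps 6, 8, 9 and 10 are bypassed.

**Step 5**
- What may go wrong: protodeiodination and stalling of the coupling, because a tetra-ortho-substituted biaryl bond has to form.
- Fallback, from 5 back to 6:
  - Half of iodide 5 is converted by Miyaura borylation (B2pin2, PdCl2(dppf), KOAc, dioxane, 90 °C) into the pinacol boronate F5.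
  - F5 is cross-coupled with the other half of 5 in a Suzuki–Miyaura reaction suited to hindered partners (Pd(OAc)2, SPhos, K3PO4, toluene/H2O, 100 °C) to give 6.

**Step 9**
- What may go wrong: self-condensation of the C4 cation with C8 of another molecule, elimination towards the flav-3-ene, or slow acid-induced opening at C2–O1 with erosion of configuration.
- Fallback, from 14 directly to 16:
  - The solvolysis is replaced by an oxidative cleavage of the benzylic methyl ethers with DDQ (CH2Cl2/pH 7 buffer, rt).
  - Hydride abstraction from C4–H, which is activated by the methoxy group and by the trioxygenated ring A, gives an oxocarbenium ion. Water adds to it, and the hemiketal collapses to the ketone.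
  - Compound 15 and step 10 are skipped, and no compound outside the list is made (F0).

## Further compounds

F1 | step 8 | 1,1'-[2,2',6,6'-tetrakis(benzyloxy)-4,4'-bis(methoxymethoxy)biphenyl-3,3'-diyl]diethanol (diastereomer mixture) | CC(O)c1c(OCOC)cc(OCc2ccccc2)c(-c2c(OCc3ccccc3)cc(OCOC)c(C(C)O)c2OCc2ccccc2)c1OCc1ccccc1
F2 | step 8 | 3,3'-diacetyl-2,2',6,6'-tetrakis(benzyloxy)-4,4'-bis(methoxymethoxy)biphenyl | CC(=O)c1c(OCOC)cc(OCc2ccccc2)c(-c2c(OCc3ccccc3)cc(OCOC)c(C(C)=O)c2OCc2ccccc2)c1OCc1ccccc1
F3 | step 8 | bis[(E)-3-(dimethylamino)acryloyl] analogue of F2 | CN(C)/C=C/C(=O)c1c(OCOC)cc(OCc2ccccc2)c(-c2c(OCc3ccccc3)cc(OCOC)c(C(=O)/C=C/N(C)C)c2OCc2ccccc2)c1OCc1ccccc1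
F4 | step 8 | 5,5'',7,7''-tetrakis(benzyloxy)-6,6''-bichromone | O=c1ccoc2cc(OCc3ccccc3)c(-c3c(OCc4ccccc4)cc4occc(=O)c4c3OCc3ccccc3)c(OCc3ccccc3)c12
F5 | step 5 | 2,4-bis(benzyloxy)-6-(methoxymethoxy)-3-(4,4,5,5-tetramethyl-1,3,2-dioxaborolan-2-yl)benzaldehyde | O=Cc1c(OCc2ccccc2)c(B2OC(C)(C)C(C)(C)O2)c(OCc2ccccc2)cc1OCOC
F0 | step 9 | none | none
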